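**Retrosynthetic overview**

- The target is traced back through hydrogenolysis of two benzyl ethers and a C(sp3)–C(sp2) reductive coupling between an aryl bromide and a 4-(bromomethyl) lactone, which itself comes from a 4-(hydroxymethyl) lactone.
- The strategy rests on C4 of the γ-lactone ring (O1, carbonyl C2, carbinol C3, methine C4, methylene C5). C4 carries C5 and the benzylic CH2; before the aryl group is attached these are two identical CH2OH arms, so C4 is a prochiral centre next to the quaternary stereocentre C3.
- Key disconnection: O1–C2. An acyclic bis(hydroxymethyl) hydroxy amide closes the lactone with either arm, and the two lactones equilibrate by translactonisation to the 3,4-trans isomer. This is the only ring of the target made in the route; the aromatic rings are bought.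
- C3 is set by self-regeneration of stereocentres from (R)-malic acid (benzylation of its pivalaldehyde acetal). This avoids an aldol on an arylpyruvate ester, which exists largely as its enol.
- The two arms are then built by dianion hydroxymethylation and ester reduction, which erases any C4 configuration.

Key step: step 8

Remark: the acyl group at C2 of the lactonisation precursor is carried as a pyrrolidine amide, because a C2 methyl ester could not be distinguished from the ester that is reduced to make the second arm and would lactonise during that reduction; the O1–C2 closure and the equilibration are the same as for an ester.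

**Route**

Step 1
Reactants: 1 (R)-malic acid
Product: 2 [(2R,4R)-2-tert-butyl-5-oxo-1,3-dioxolan-4-yl]acetic acid
Conditions: t-BuCHO, TsOH·H2O (cat.), H2SO4 (cat.), pentane, reflux, Dean–Stark; recrystallisation
Reagents that add atoms: pivalaldehyde CC(C)(C)C=O
Why: Acid-catalysed acetalisation of the α-hydroxy acid with pivalaldehyde (Seebach dioxolanone formation) should give mainly the cis acetal, whose new acetal stereocentre is set under thermodynamic control by the existing carbinol centre, and crystallisation removes the trans isomer.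

Step 2
Reactants: 3 4-(benzyloxy)-3-methoxybenzyl alcohol
Product: 4 1-(benzyloxy)-4-(bromomethyl)-2-methoxybenzene
Conditions: PBr3 (0.4 equiv), Et2O, 0 °C; used at once
Reagents that add atoms: phosphorus tribromide BrP(Br)Br
Why: Bromination of an electron-rich benzylic alcohol with PBr3 (SN2 displacement of a phosphite ester by bromide) is routine; no stereocentre is involved and the labile bromide is not stored.

Step 3
Reactants: 2 [(2R,4R)-2-tert-butyl-5-oxo-1,3-dioxolan-4-yl]acetic acid; 4 1-(benzyloxy)-4-(bromomethyl)-2-methoxybenzene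
Product: 6 [(2R,4R)-4-[4-(benzyloxy)-3-methoxybenzyl]-2-tert-butyl-5-oxo-1,3-dioxolan-4-yl]acetic acid, via dilithium enolate carboxylate 5 (not isolated)
Conditions: LiN(SiMe3)2 (2.2 equiv), THF, −78 °C; then 4, −78 → −20 °C; cold aq. HCl work-up
Reagents that add atoms: none
Why: Self-regeneration of stereocentres after Seebach: the ring enolate is benzylated on the face anti to the tert-butyl group, so the benzyl group replaces the former hydrogen with retention and fixes the quaternary carbinol (C3 of the lactone) as R.

Step 4
Reactants: 6 [(2R,4R)-4-[4-(benzyloxy)-3-methoxybenzyl]-2-tert-butyl-5-oxo-1,3-dioxolan-4-yl]acetic acid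
Product: 7 methyl 2-[(2R,4R)-4-[4-(benzyloxy)-3-methoxybenzyl]-2-tert-butyl-5-oxo-1,3-dioxolan-4-yl]acetate
Conditions: MeI (1.5 equiv), KHCO3 (1.5 equiv), DMF, rt
Reagents that add atoms: iodomethane CI
Why: SN2 O-methylation of the carboxylate under bicarbonate conditions should leave the base-sensitive acetal lactone intact and gives the ester needed for enolisation in step 6; no stereocentre changes.

Step 5
Reactants: 7 methyl 2-[(2R,4R)-4-[4-(benzyloxy)-3-methoxybenzyl]-2-tert-butyl-5-oxo-1,3-dioxolan-4-yl]acetate
Product: 8 methyl (3R)-4-[4-(benzyloxy)-3-methoxyphenyl]-3-hydroxy-3-(pyrrolidine-1-carbonyl)butanoate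
Conditions: pyrrolidine (5 equiv), THF, 40 °C
Reagents that add atoms: pyrrolidine C1CCNC1
Why: Aminolysis of the activated (acylal-type) dioxolanone carbonyl by the secondary amine, with loss of pivalaldehyde, should be much faster than attack on the methyl ester and turns the future C2 carboxyl into a hydride-inert tertiary amide; the quaternary centre is not touched.

Step 6
Reactants: 8 methyl (3R)-4-[4-(benzyloxy)-3-methoxyphenyl]-3-hydroxy-3-(pyrrolidine-1-carbonyl)butanoate
Product: 10 methyl (3R)-4-[4-(benzyloxy)-3-methoxyphenyl]-3-hydroxy-2-(hydroxymethyl)-3-(pyrrolidine-1-carbonyl)butanoate (both C2 epimers), via dilithium alkoxide enolate 9 (not isolated)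
Conditions: LiN(iPr)2 (2.3 equiv), THF, −78 °C; monomeric CH2O (gas stream), −78 → −45 °C; aq. NH4Cl at −78 °C
Reagents that add atoms: formaldehyde C=O
Why: Dianion aldol of a β-hydroxy ester (Frater–Seebach-type alkoxide enolate) with formaldehyde adds the one-carbon arm at the only enolisable position; the new centre forms as a mixture, which does not matter because it stops being stereogenic in step 7.

Step 7
Reactants: 10 methyl (3R)-4-[4-(benzyloxy)-3-methoxyphenyl]-3-hydroxy-2-(hydroxymethyl)-3-(pyrrolidine-1-carbonyl)butanoate
Product: 11 (2R)-2-[4-(benzyloxy)-3-methoxybenzyl]-2,4-dihydroxy-3-(hydroxymethyl)-1-(pyrrolidin-1-yl)butan-1-one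
Conditions: LiBH4 (4 equiv), THF, 0 °C → rt; aq. NH4Cl
Reagents that add atoms: none
Why: Chemoselective LiBH4 reduction of the methyl ester in the presence of the tertiary amide gives the second hydroxymethyl arm, makes both arms identical and so merges the two epimers of 10 into one triol with C3 as its only stereocentre.

Step 8
Reactants: 11 (2R)-2-[4-(benzyloxy)-3-methoxybenzyl]-2,4-dihydroxy-3-(hydroxymethyl)-1-(pyrrolidin-1-yl)butan-1-one
Product: 13 (3R,4R)-3-[4-(benzyloxy)-3-methoxybenzyl]-3-hydroxy-4-(hydroxymethyl)dihydrofuran-2(3H)-one, via C4-epimeric lactone 12 (not isolated)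
Conditions: 2 M HCl, 1,4-dioxane, 70 °C; then DBU (cat.), CH2Cl2, rt, to constant ratio; chromatography
Reagents that add atoms: none
Why: Under acid one of the two diastereotopic hydroxymethyl oxygens adds to the protonated amide carbonyl and the tetrahedral intermediate expels pyrrolidine as its ammonium salt, which makes the O1–C2 closure irreversible (N-to-O acyl transfer, the acid-mediated lactonisation of γ-hydroxy amides). The ring closes in the 5-exo-trig mode with either arm, so 13 and its C4 epimer 12 should both form. The free arm of each lactone can add back to the lactone carbonyl through a 1-hydroxy-2,6-dioxabicyclo[2.2.1]heptane hemi-orthoester, so the two interconvert by translactonisation, the known behaviour of butyrolactones with a hydroxymethyl group on C4. C3 is untouched, and the new stereocentre C4 is set under thermodynamic control by C3: the arm left free should prefer the face of the small C3 hydroxyl, to which it can also hydrogen-bond, and avoid the C3 benzyl group. The step needs selection between two diastereotopic groups, and this is secured by that size difference together with the reversibility; the minor epimer can be separated and returned to the equilibration.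

Step 9
Reactants: 13 (3R,4R)-3-[4-(benzyloxy)-3-methoxybenzyl]-3-hydroxy-4-(hydroxymethyl)dihydrofuran-2(3H)-one
Product: 14 (3R,4R)-3-[4-(benzyloxy)-3-methoxybenzyl]-4-(bromomethyl)-3-hydroxydihydrofuran-2(3H)-one
Conditions: CBr4 (1.3 equiv), PPh3 (1.4 equiv), CH2Cl2, 0 °C
Reagents that add atoms: tetrabromomethane BrC(Br)(Br)Br
Why: Appel bromination should convert only the primary alcohol, removes the hydroxyl needed for translactonisation and so locks C4 without touching it; a bromide is chosen to match the reactivity of the aryl bromide in step 11.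

Step 10
Reactants: 15 4-bromo-2-methoxyphenol
Product: 16 1-(benzyloxy)-4-bromo-2-methoxybenzene
Conditions: BnBr (1.1 equiv), K2CO3, acetone, reflux
Reagents that add atoms: benzyl bromide BrCc1ccccc1
Why: Williamson etherification of the phenoxide masks the acidic phenol, which would otherwise interfere with the reductive coupling; no stereocentre is involved.

Step 11
Reactants: 14 (3R,4R)-3-[4-(benzyloxy)-3-methoxybenzyl]-4-(bromomethyl)-3-hydroxydihydrofuran-2(3H)-one; 16 1-(benzyloxy)-4-bromo-2-methoxybenzene
Product: 17 (3R,4R)-3,4-bis[4-(benzyloxy)-3-methoxybenzyl]-3-hydroxydihydrofuran-2(3H)-one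
Conditions: NiI2 (10 mol %), 4,4'-dimethoxy-2,2'-bipyridine (10 mol %), Zn (2 equiv), NaI (0.25 equiv), pyridine (10 mol %), DMPU, 60 °C
Reagents that add atoms: none
Why: Nickel-catalysed reductive cross-electrophile coupling of an aryl bromide with a primary alkyl bromide (Weix-type, zinc as reductant) forms the C(sp3)–C(sp2) bond under neutral conditions that tolerate the lactone and the free tertiary hydroxyl; the reacting carbon is a primary CH2 and neither stereocentre is at risk.

Step 12
Reactants: 17 (3R,4R)-3,4-bis[4-(benzyloxy)-3-methoxybenzyl]-3-hydroxydihydrofuran-2(3H)-one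
Product: 18 (+)-nortrachelogenin, (3R,4R)-3-hydroxy-3,4-bis(4-hydroxy-3-methoxybenzyl)dihydrofuran-2(3H)-one
Conditions: H2 (1 atm), 10% Pd/C, EtOAc/MeOH, rt
Reagents that add atoms: none
Why: Hydrogenolysis of both benzyl aryl ethers over Pd/C frees the two phenols; the lactone and the non-benzylic tertiary alcohol are inert and both stereocentres stay as set.

**Compound list**

1 | (R)-malic acid | O[C@H](CC(=O)O)C(=O)O | starting material
2 | [(2R,4R)-2-tert-butyl-5-oxo-1,3-dioxolan-4-yl]acetic acid | CC(C)(C)[C@@H]1O[C@H](CC(=O)O)C(=O)O1 | intermediate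
3 | 4-(benzyloxy)-3-methoxybenzyl alcohol | COc1cc(CO)ccc1OCc1ccccc1 | starting material
4 | 1-(benzyloxy)-4-(bromomethyl)-2-methoxybenzene | COc1cc(CBr)ccc1OCc1ccccc1 | intermediate
5 | dilithium enolate carboxylate of 2 | [Li+].[Li+].CC(C)(C)[C@@H]1OC(CC(=O)[O-])=C([O-])O1 | intermediate (not isolated)
6 | [(2R,4R)-4-[4-(benzyloxy)-3-methoxybenzyl]-2-tert-butyl-5-oxo-1,3-dioxolan-4-yl]acetic acid | CC(C)(C)[C@@H]1O[C@](Cc2ccc(OCc3ccccc3)c(OC)c2)(CC(=O)O)C(=O)O1 | intermediate
7 | methyl 2-[(2R,4R)-4-[4-(benzyloxy)-3-methoxybenzyl]-2-tert-butyl-5-oxo-1,3-dioxolan-4-yl]acetate | CC(C)(C)[C@@H]1O[C@](Cc2ccc(OCc3ccccc3)c(OC)c2)(CC(=O)OC)C(=O)O1 | intermediate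
8 | methyl (3R)-4-[4-(benzyloxy)-3-methoxyphenyl]-3-hydroxy-3-(pyrrolidine-1-carbonyl)butanoate | O[C@](Cc1ccc(OCc2ccccc2)c(OC)c1)(CC(=O)OC)C(=O)N1CCCC1 | intermediate
9 | dilithium alkoxide enolate of 8 | [Li+].[Li+].[O-][C@](Cc1ccc(OCc2ccccc2)c(OC)c1)(C=C([O-])OC)C(=O)N1CCCC1 | intermediate (not isolated)
10 | methyl (3R)-4-[4-(benzyloxy)-3-methoxyphenyl]-3-hydroxy-2-(hydroxymethyl)-3-(pyrrolidine-1-carbonyl)butanoate (C2 epimers) | O[C@](Cc1ccc(OCc2ccccc2)c(OC)c1)(C(CO)C(=O)OC)C(=O)N1CCCC1 | intermediate
11 | (2R)-2-[4-(benzyloxy)-3-methoxybenzyl]-2,4-dihydroxy-3-(hydroxymethyl)-1-(pyrrolidin-1-yl)butan-1-one | OCC(CO)[C@](O)(Cc1ccc(OCc2ccccc2)c(OC)c1)C(=O)N1CCCC1 | intermediate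
12 | (3R,4S)-3-[4-(benzyloxy)-3-methoxybenzyl]-3-hydroxy-4-(hydroxymethyl)dihydrofuran-2(3H)-one | OC[C@H]1COC(=O)[C@@]1(O)Cc1ccc(OCc2ccccc2)c(OC)c1 | intermediate (not isolated)
13 | (3R,4R)-3-[4-(benzyloxy)-3-methoxybenzyl]-3-hydroxy-4-(hydroxymethyl)dihydrofuran-2(3H)-one | OC[C@@H]1COC(=O)[C@@]1(O)Cc1ccc(OCc2ccccc2)c(OC)c1 | intermediate
14 | (3R,4R)-3-[4-(benzyloxy)-3-methoxybenzyl]-4-(bromomethyl)-3-hydroxydihydrofuran-2(3H)-one | BrC[C@@H]1COC(=O)[C@@]1(O)Cc1ccc(OCc2ccccc2)c(OC)c1 | intermediate
15 | 4-bromo-2-methoxyphenol | COc1cc(Br)ccc1O | starting material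
16 | 1-(benzyloxy)-4-bromo-2-methoxybenzene | COc1cc(Br)ccc1OCc1ccccc1 | intermediate
17 | (3R,4R)-3,4-bis[4-(benzyloxy)-3-methoxybenzyl]-3-hydroxydihydrofuran-2(3H)-one | COc1cc(C[C@@H]2COC(=O)[C@@]2(O)Cc2ccc(OCc3ccccc3)c(OC)c2)ccc1OCc1ccccc1 | intermediate
18 | (+)-nortrachelogenin | COc1cc(C[C@@H]2COC(=O)[C@@]2(O)Cc2ccc(O)c(OC)c2)ccc1O | target

**Step count**

Total step count: 12. Longest linear sequence: 10 steps (steps 1, 3, 4, 5, 6, 7, 8, 9, 11, 12); steps 2 and 10 prepare the two aryl partners.

**Steps most likely to fail**

Step 8. The thermodynamic preference between the two arms may be too small, or equilibration may stall, so that diastereotopic-group selectivity is poor. The fallback replaces the intrinsic bias by a covalent template. It sets out from 12, as its unseparated mixture with 13, and comes back at 13. The mixture would be heated with phenylboronic acid in toluene (Dean–Stark, cat. TsOH). Only the lactone in which the C3 hydroxyl and the C4 hydroxymethyl group are cis can form a six-membered cyclic boronate, so translactonisation should drain the mixture into the cyclic phenylboronate of 13 F1. Transesterification with pinacol in CH2Cl2 at rt under neutral conditions would release 13, which would be brominated at once as in step 9.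

Step 6. The tertiary aldolate may undergo retro-aldol cleavage, and hydroxymethylation with gaseous formaldehyde may be incomplete or occur twice. The fallback replaces the aldol by an alkylation. It sets out from 8 and comes back at 11. The dianion 9 would be C-alkylated with 2-(trimethylsilyl)ethoxymethyl chloride (THF, −78 → −40 °C) to give the SEM ether ester F2. LiBH4 in THF would reduce its ester to the mono-protected diol amide F3. Bu4NF in DMPU at 80 °C would then remove the SEM group and give the triol amide 11.

Step 11. The alkylnickel intermediate may suffer hydrodehalogenation or β-hydride elimination, and the electron-rich aryl bromide may homocouple. The fallback replaces the coupling of two electrophiles by a Negishi coupling with a preformed aryl nucleophile. It sets out from 16 and comes back at 17. Bromine–lithium exchange on 16 (n-BuLi, THF, −78 °C) and transmetalation with ZnCl2 would give [4-(benzyloxy)-3-methoxyphenyl]zinc chloride F4. This would be coupled with bromide 14 under conditions for unactivated primary alkyl bromides (Pd2(dba)3, tricyclopentylphosphine, N-methylimidazole, THF/NMP, 80 °C), with one extra equivalent of F4 to allow for the tertiary hydroxyl, to give 17.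

**Further compounds**

F1 | step 8 | cyclic phenylboronate of 13 (boron bridging the C3 oxygen and the C4 CH2O group) | O1C[C@@H]2COC(=O)[C@@]2(OB1c1ccccc1)Cc1ccc(OCc2ccccc2)c(OC)c1
F2 | step 6 | methyl (3R)-4-[4-(benzyloxy)-3-methoxyphenyl]-3-hydroxy-3-(pyrrolidine-1-carbonyl)-2-{[2-(trimethylsilyl)ethoxy]methyl}butanoate | O[C@](Cc1ccc(OCc2ccccc2)c(OC)c1)(C(COCC[Si](C)(C)C)C(=O)OC)C(=O)N1CCCC1
F3 | step 6 | (2R)-2-[4-(benzyloxy)-3-methoxybenzyl]-2,4-dihydroxy-1-(pyrrolidin-1-yl)-3-{[2-(trimethylsilyl)ethoxy]methyl}butan-1-one | OCC(COCC[Si](C)(C)C)[C@](O)(Cc1ccc(OCc2ccccc2)c(OC)c1)C(=O)N1CCCC1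
F4 | step 11 | [4-(benzyloxy)-3-methoxyphenyl]zinc chloride | COc1cc([Zn]Cl)ccc1OCc1ccccc1
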